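## The problem

Kushenol C is a flavonol: a 3-hydroxy-4H-chromen-4-one (rings A and C) with hydroxyls at C5 and C7, a 2,4-dihydroxyphenyl ring B on C2 and a ten-carbon lavandulyl chain on C8. Ring A is a phloroglucinol nucleus in which only C6 is unsubstituted, so the first task is regiochemical: the chain must lie between O1 and the C7 oxygen, and the acyl carbon C4 between O1 and the C5 oxygen. The only stereocentre, C2'' of the chain (R), is separated from the rings by a methylene group and carries only carbon substituents. Nothing in the flavonol can set or correct it, so it has to arrive in an enantiopure building block and then be left alone. The chain holds a 1,1-disubstituted and a trisubstituted alkene, which rules out hydrogenolysis, boron trihalides, peracids and dioxiranes; protic acid can add the 7-OH across either alkene or protonate the isopropenyl group next to the stereocentre. The four phenolic oxygens must therefore be unmasked at the end under mild acid, and the C3 hydroxyl must come from an oxidant that attacks an enone but not an isolated alkene. The feature that permits the key step is that C4a and C8a are adjacent carbons of ring A, C4a carrying the acyl carbon C4 and C8a carrying O1, with the C5 oxygen next to C4a. An aryne across C4a–C8a, polarised by that oxygen, can take up a carboxylate oxygen at C8a and the acyl carbon at C4a in one operation.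

## Retrosynthesis

Flavonoid numbering is used for ring positions; chain atoms are C1'' to C5''.

**Protecting groups (34 from 33).** The last intermediate is the flavonol 33 with methoxymethyl (MOM) ethers on the C5, C7, C2' and C4' oxygens and the C3 hydroxyl free. Benzyl ethers would need hydrogenolysis and methyl ethers boron trihalides, both excluded by the chain. MOM ethers come off in dilute acidic methanol, survive organolithiums, fluoride at 125 °C and alkaline peroxide, and act as ortho-directors earlier on. The forward step must cleave four acetals without protonating the alkenes.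

**Ring C (33 from 31).** The O1–C2 bond and the C3–O bond are cut together, which leads to the 2'-hydroxychalcone 31 and an Algar–Flynn–Oyamada closure. The neighbouring cut, closing a flavone first and oxidising C3 afterwards, costs at least two more steps and needs either an electrophilic oxidant or a strong base. Chalcone 31 is open-chain and already has every carbon of the target. The forward reaction must close six-membered (flavonol) and not five-membered (aurone).

**Key disconnection (31 from 22 and 27).** The C4–C4a and O1–C8a bonds are cut together: the aryne 29 released from the ortho-silylaryl triflate 22 inserts into the C–O bond of the cinnamic acid 27. The neighbouring cuts are less attractive. Friedel–Crafts or Hoesch acylation of a lavandulyl phloroglucinol needs strong acid and must distinguish C6 from C8. A Claisen–Schmidt condensation needs a 2-hydroxyacetophenone that is itself made by a further metalation and acylation. The aryne cut places the acyl group and the free hydroxyl in the correct relationship in one step and brings in C2, C3 and ring B as a two-step cinnamic acid. The forward reaction must add oxygen at C8a and not C4a, transfer the acyl group faster than the aryl anion is protonated, and capture the aryne faster than it reacts with the alkenes of its own side chain.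

**Cinnamic acid (27 from 24 and 25; 24 from 23).** The C2–C3 alkene is cut by a Knoevenagel–Doebner condensation of 2,4-bis(methoxymethoxy)benzaldehyde 24 with malonic acid 25. Aldehyde 24 comes from 2,4-dihydroxybenzaldehyde 23. The route is basic throughout and gives the E acid directly.

**Aryne precursor (22 from 20; 20 from 18 and 9).** The triflate and the silyl group of 22 both derive from one aryl N-isopropylcarbamate (20), whose carbamate has served as ortho-director and is converted into the triflate in one flask through phenol 21. The C8–C1'' bond is cut next, to aryl iodide 18 and the alkylzinc reagent 19 made from (S)-lavandulyl iodide 9, for a Negishi coupling. Direct alkylation of an ortho-lithiated carbamate with 9 would ask a hindered aryllithium to displace a β-branched primary iodide whose β-hydrogen is allylic, so elimination to a conjugated diene is the likely result.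

**Ring A iodide (18 from 12; 12 from 11; 11 from 10).** The C–Si and C–I bonds of 18 are both cut back to carbamate 12, whose two ortho positions are equivalent and each flanked by a MOM ether. With the nitrogen silylated (13), the carbamate directs lithiation to one ortho position and chlorotrimethylsilane traps aryllithium 14. The N-silylated product 15 is itself the substrate of the second lithiation (16) and the iodine quench (17), so the two metalations share one flask and one N-protection. Silicon is introduced before iodine so that no aryl iodide meets butyllithium, and both lithiations are done on simple material with the chain entering late. Carbamate 12 comes from 3,5-bis(methoxymethoxy)phenol 11 and this from phloroglucinol 10. The forward step must metalate beside the carbamate and not between the two MOM ethers.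

**Side chain (9 from 8; 8 from 7; 7 from 4 and 5; 4 from 1 and 2).** The stereocentre is made by deconjugative alkylation of the dienolate 6 of the senecioyl oxazolidinone 4 with prenyl bromide 5. This forms the C2''–C3'' bond and places the isopropenyl group in one step. Reduction of 7 gives (S)-lavandulol 8, and iodination gives 9. Resolution of racemic lavandulol is shorter but discards half the material and depends on an enzyme distinguishing a stereocentre one carbon removed from the hydroxyl. The auxiliary route gives absolute control from achiral five-carbon pieces, and the auxiliary 1 is recovered.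

## Roads not taken

**Alternative 1:** The cut goes through ring A itself. The C8–C8a, C6–C7 and C4a–C8a bonds would be made in a Danheiser benzannulation of 3-ethoxycyclobut-2-enone A1 with the lavandulyl-substituted triisopropylsilyl ynol ether A2. On heating, A1 opens to a vinylketene that adds to the alkyne of A2. The new cyclobutenone opens again and closes by 6π electrocyclisation to the phenol A3. In A3 the hydroxyl (later O1), the silyl ether (later the C7 oxygen) and the ethyl ether (later the C5 oxygen) are all different, and the chain lies between the first two.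

- Merits: the substitution pattern of ring A is fixed by connectivity and not by a choice between similar positions. There is no organolithium regiochemistry and no aryne next to alkenes, and the conditions are neutral.
- Weak points: A3 lacks C4, so a separate acylation must still choose between the two free ring positions. The C5 ethyl ether cannot be removed under conditions the chain tolerates unless A1 is replaced by a less accessible cyclobutenone. A2 needs a two-carbon extension of 9 and ynolate chemistry. The ketene intermediates can also add to the side-chain alkenes.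
- Comparison: in regiochemical certainty for ring A this road is better than the chosen plan, which depends on the direction of two ortho-metalations and one aryne addition. The chosen plan installs C4 and O1 together, keeps one acid-labile protecting group throughout and reaches the chalcone in fewer steps.

**Alternative 2:** The cut is the C3–C4 bond. A triazolium-derived carbene would convert the ring A aldehyde of dialdehyde A4 into an acyl anion equivalent that adds to the aliphatic aldehyde on the ether side chain. This closes ring C as the 3-hydroxyflavanone A5, a mixture at C2 and C3 that does not matter because both centres become trigonal.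

- Merits: the ring size is fixed by the tether, so no aurone can form. The C3 oxygen arrives with the ring and no peroxide is used. A5 needs only dehydrogenation, and it has the constitution of the transient intermediate 32 of the chosen route.
- Weak points: A4 is hard to make and to keep. It requires O-alkylation of a hindered, hydrogen-bonded phenol with an α-halo arylacetaldehyde equivalent. The resulting α-aryloxy aldehyde is enolisable and its benzylic ether, next to an electron-rich ring B, ionises easily. The cross-benzoin must start at the aromatic aldehyde, which has two ortho substituents and is the less reactive partner; the reverse sense gives the 3-keto-4-hydroxy isomer. The ring A aldehyde needs the same metalation groundwork as the chosen plan, and an oxidation step is added.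
- Comparison: for the certainty of ring C closure this road is better than an Algar–Flynn–Oyamada reaction on a 6'-alkoxychalcone. The chosen plan has simple, stable precursors and a shorter sequence.

**Alternative 3:** The cut is the O1–C2 bond at the flavone oxidation level. Diethylamine would add to the ortho-hydroxyaryl ynone A6 to give an enaminone, and the phenol oxygen would then displace the amine at C2 to close ring C as the flavone A7.

- Merits: closure is reliably six-membered, and the conditions are mild and compatible with MOM ethers and the alkenes.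
- Weak points: A7 has the wrong oxidation level at C3. Dioxirane epoxidation of the flavone is excluded by the side chain, and C3 lithiation, borylation and oxidation add strongly basic steps. A6 must be built from a ring A carbonyl compound and an aryl alkyne with an oxidation in between, about three steps more overall.
- Comparison: ring closure is more reliable here than in the chosen plan, which in return introduces the C3 hydroxyl in the ring-closing step. A7 is kept in reserve: the fallback to step 13 passes through the same flavone.

Key step: step 12

Remark: the side-chain stereocentre keeps one spatial arrangement from 7 to 34; its descriptor is S in 7, 8, 9 and 19 and R from 20 onward only because CH2–aryl ranks below isopropenyl whereas C(=O)N, CH2O, CH2I and CH2Zn rank above it.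

Remark: compounds 1, 2, 5, 10, 23 and 25 are taken as commercial.

## Route

Step 1
Reactants: 1 (S)-4-benzyl-1,3-oxazolidin-2-one; 2 3-methylbut-2-enoyl chloride
Product: 4 (S)-4-benzyl-3-(3-methylbut-2-enoyl)-1,3-oxazolidin-2-one, via lithium oxazolidinide 3 (not isolated)
Conditions: n-BuLi, THF, −78 °C; then 2, −78 to 0 °C
Reagents that add atoms: none
Why: N-acylation of the lithiated oxazolidinone with an acid chloride, the standard entry to N-acyl oxazolidinones; the amide anion 3 is not basic enough to deconjugate the enoyl chloride through a vinylketene.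

Step 2
Reactants: 4 (S)-4-benzyl-3-(3-methylbut-2-enoyl)-1,3-oxazolidin-2-one; 5 1-bromo-3-methylbut-2-ene (prenyl bromide)
Product: 7 (S)-4-benzyl-3-[(2S)-5-methyl-2-(prop-1-en-2-yl)hex-4-enoyl]-1,3-oxazolidin-2-one, via sodium Z-dienolate 6 (not isolated)
Conditions: NaN(SiMe3)2, THF, −78 °C; then 5, −78 to −40 °C
Reagents that add atoms: none
Why: Deconjugative Evans alkylation: the base removes a γ-hydrogen to give the chelated Z-dienolate 6, which reacts with the allylic bromide at its α-carbon on the face opposite the benzyl group of the auxiliary; this sets the chain stereocentre (2S here, the arrangement required in 34) and leaves the isopropenyl group out of conjugation.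

Step 3
Reactants: 7 (S)-4-benzyl-3-[(2S)-5-methyl-2-(prop-1-en-2-yl)hex-4-enoyl]-1,3-oxazolidin-2-one
Product: 8 (S)-lavandulol [(2S)-5-methyl-2-(prop-1-en-2-yl)hex-4-en-1-ol]
Conditions: LiBH4, THF, 0 °C to rt; aq NH4Cl work-up
Reagents that add atoms: none
Why: Reductive removal of the auxiliary: borohydride attacks the exocyclic imide carbonyl and the released oxazolidinone 1 is recovered; the weakly basic reagent should neither epimerise nor conjugate the α-stereocentre before it is reduced.

Step 4
Reactants: 8 (S)-lavandulol
Product: 9 (S)-lavandulyl iodide [(5S)-6-iodo-2-methyl-5-(prop-1-en-2-yl)hex-2-ene]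
Conditions: I2, PPh3, imidazole, CH2Cl2, 0 °C to rt
Reagents that add atoms: iodine, II
Why: Appel-type iodination of a primary alcohol by SN2 displacement of the oxyphosphonium group; the stereocentre is one carbon away and is not involved.

Step 5
Reactants: 10 phloroglucinol (benzene-1,3,5-triol)
Product: 11 3,5-bis(methoxymethoxy)phenol
Conditions: MOMCl (2 equiv), iPr2NEt, DMF, 0 °C to rt; chromatographic separation from the mono- and tris-ethers
Reagents that add atoms: chloromethyl methyl ether, COCCl
Why: O-Alkylation of a symmetric triol with a chloromethyl ether; the three hydroxyls are equivalent, so only the degree of alkylation has to be controlled, by stoichiometry and chromatography, with the mono-ether returned to the reaction.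

Step 6
Reactants: 11 3,5-bis(methoxymethoxy)phenol
Product: 12 3,5-bis(methoxymethoxy)phenyl N-isopropylcarbamate
Conditions: iPrNCO, Et3N (cat.), CH2Cl2, rt
Reagents that add atoms: isopropyl isocyanate, CC(C)N=C=O
Why: Amine-catalysed addition of the phenol to the isocyanate; the secondary carbamate is chosen because it is a strong ortho-director once N-silylated and is later removed by elimination instead of hydrolysis or hydride.

Step 7
Reactants: 12 3,5-bis(methoxymethoxy)phenyl N-isopropylcarbamate
Product: 18 2-iodo-3,5-bis(methoxymethoxy)-6-(trimethylsilyl)phenyl N-isopropylcarbamate, via N-silyl carbamate 13 (not isolated), via first aryllithium 14 (not isolated), via N-silyl C-silyl carbamate 15 (not isolated), via second aryllithium 16 (not isolated), via N-silyl aryl iodide 17 (not isolated)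
Conditions: TBSOTf, TMEDA, Et2O, 0 °C to rt; n-BuLi, TMEDA, −78 °C; TMSCl (1.1 equiv), −78 °C to rt; volatiles removed in vacuo, fresh Et2O; n-BuLi, TMEDA, −78 °C; I2, THF, −78 °C to rt; aq Na2S2O3 then aq NaHSO4 work-up
Reagents that add atoms: chlorotrimethylsilane, C[Si](C)(C)Cl; iodine, II
Why: Two directed ortho-metalations run in one flask by the in situ N-silylation protocol for secondary aryl carbamates: TBSOTf/TMEDA masks the N–H, n-BuLi/TMEDA removes the hydrogen between the carbamate and a MOM ether, where both groups bind lithium, and TMSCl traps aryllithium 14 to give 15, which keeps its N-silyl group and is therefore lithiated directly at the one remaining position flanked by carbamate and MOM ether before the iodine quench. Residual chlorosilane is stripped off with the solvent between the two metalations so that it cannot consume the second charge of base, silicon goes in before iodine so that no aryl iodide is exposed to n-BuLi, and the N–Si bond is hydrolysed during work-up.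

Step 8
Reactants: 18 2-iodo-3,5-bis(methoxymethoxy)-6-(trimethylsilyl)phenyl N-isopropylcarbamate; 9 (S)-lavandulyl iodide
Product: 20 3,5-bis(methoxymethoxy)-2-[(2R)-5-methyl-2-(prop-1-en-2-yl)hex-4-en-1-yl]-6-(trimethylsilyl)phenyl N-isopropylcarbamate, via lavandulylzinc iodide 19 (not isolated)
Conditions: 9, Zn dust (activated with BrCH2CH2Br and TMSCl), LiCl, THF, 40 °C; then 18, Pd(OAc)2 (cat.), SPhos (cat.), THF, 50 °C
Reagents that add atoms: none
Why: Negishi coupling: zinc inserts into the primary C–I bond of 9 to give the homoallylic alkylzinc iodide 19, whose stereocentre is not the metal-bearing carbon, and zerovalent palladium carrying the bulky biarylphosphine joins it to the hindered aryl iodide with reductive elimination faster than β-hydride elimination; alkylzinc halides tolerate a carbamate N–H, and no bond to the stereocentre is made or broken.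

Step 9
Reactants: 20 3,5-bis(methoxymethoxy)-2-[(2R)-5-methyl-2-(prop-1-en-2-yl)hex-4-en-1-yl]-6-(trimethylsilyl)phenyl N-isopropylcarbamate
Product: 22 3,5-bis(methoxymethoxy)-2-[(2R)-5-methyl-2-(prop-1-en-2-yl)hex-4-en-1-yl]-6-(trimethylsilyl)phenyl trifluoromethanesulfonate, via ortho-silyl phenol 21 (not isolated)
Conditions: DBU, Et2NH, MeCN, 40 °C; then PhNTf2, 40 °C
Reagents that add atoms: N-phenylbis(trifluoromethanesulfonimide), O=S(=O)(N(c1ccccc1)S(=O)(=O)C(F)(F)F)C(F)(F)F
Why: DBU removes the carbamate N–H proton and isopropyl isocyanate is expelled (E1cB), diethylamine scavenging it as a urea; the hindered phenoxide of 21 is sulfonylated in the same flask by PhNTf2, and the aryl–silicon bond is inert in the absence of fluoride.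

Step 10
Reactants: 23 2,4-dihydroxybenzaldehyde
Product: 24 2,4-bis(methoxymethoxy)benzaldehyde
Conditions: MOMCl (3 equiv), iPr2NEt, CH2Cl2, 0 °C to rt
Reagents that add atoms: chloromethyl methyl ether, COCCl
Why: Standard MOM protection of both phenols; excess reagent and a longer reaction time are used for the hydroxyl that is hydrogen-bonded to the aldehyde.

Step 11
Reactants: 24 2,4-bis(methoxymethoxy)benzaldehyde; 25 malonic acid
Product: 27 (E)-3-[2,4-bis(methoxymethoxy)phenyl]prop-2-enoic acid, via arylidenemalonic acid 26 (not isolated)
Conditions: pyridine, piperidine (cat.), 90 °C; work-up at pH 4–5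
Reagents that add atoms: none
Why: Knoevenagel–Doebner condensation: piperidine-catalysed condensation gives the arylidenemalonic acid 26, which loses CO2 in hot pyridine to give the E acid; the medium is basic throughout and the mildly acidic work-up should preserve the acetals.

Step 12
Reactants: 22 3,5-bis(methoxymethoxy)-2-[(2R)-5-methyl-2-(prop-1-en-2-yl)hex-4-en-1-yl]-6-(trimethylsilyl)phenyl trifluoromethanesulfonate; 27 (E)-3-[2,4-bis(methoxymethoxy)phenyl]prop-2-enoic acid
Product: 31 (E)-3-[2,4-bis(methoxymethoxy)phenyl]-1-{2-hydroxy-4,6-bis(methoxymethoxy)-3-[(2R)-5-methyl-2-(prop-1-en-2-yl)hex-4-en-1-yl]phenyl}prop-2-en-1-one, via cesium cinnamate 28 (not isolated), via aryne 29 (not isolated), via aryl anion 30 (not isolated)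
Conditions: 27 (2.5 equiv), CsF (7 equiv), THF, rt; then 22, 125 °C, sealed tube
Reagents that add atoms: none
Why: Fluoride attacks silicon in 22 and triflate leaves, releasing aryne 29 across C4a–C8a; the carboxylate 28 adds through oxygen to C8a, because the C5 methoxymethoxy group next to C4a distorts the aryne so that the remote terminus C8a is the flatter, more electrophilic carbon and the negative charge develops at C4a beside the electron-withdrawing C–O bond. The aryl anion 30 then attacks its own ester carbonyl through a four-centre transition structure, and collapse moves the acyl group from oxygen to C4a and leaves the C8a phenoxide, a net 1,3 O-to-C acyl shift of the anionic Fries type. The closest known reaction is the insertion of arynes from ortho-silylaryl triflates into the C–O bond of carboxylic acids (CsF, THF, 125 °C), which gives ortho-hydroxyaryl ketones. Two skeletal bonds (O1–C8a and C4–C4a) are formed, no ring is closed and no stereocentre is created; the side-chain centre carries no acidic hydrogen and is untouched. Regioselectivity across the aryne is the selectivity needed, and the C5 oxygen secures it, the C8 alkyl group opposing it only sterically. Acyl transfer must outrun protonation of 30, which is why the acid is converted into its cesium salt before 22 is added, leaving bifluoride as the only acid present. Capture by carboxylate must also outrun an intramolecular ene reaction of the aryne with the prenyl arm of the side chain, which is why 27 is used in excess and at high concentration. The product leaves the reaction as the cesium phenoxide of the chalcone; should this phenoxide add to its own enone at 125 °C, the ring-closed isomer is returned to the chalcone by the hydroxide medium of step 13, so the outcome does not depend on it.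

Step 13
Reactants: 31 (E)-3-[2,4-bis(methoxymethoxy)phenyl]-1-{2-hydroxy-4,6-bis(methoxymethoxy)-3-[(2R)-5-methyl-2-(prop-1-en-2-yl)hex-4-en-1-yl]phenyl}prop-2-en-1-one
Product: 33 3-hydroxy-5,7-bis(methoxymethoxy)-2-[2,4-bis(methoxymethoxy)phenyl]-8-[(2R)-5-methyl-2-(prop-1-en-2-yl)hex-4-en-1-yl]-4H-chromen-4-one, via dihydroflavonol 32 (not isolated)
Conditions: H2O2 (30% aq), NaOH (aq), MeOH–THF, 0 °C to rt
Reagents that add atoms: hydrogen peroxide, OO
Why: Algar–Flynn–Oyamada reaction: in alkaline H2O2 the phenoxide closes ring C by 6-endo-trig addition of O1 to C2 while C3 is hydroxylated by hydroperoxide, giving the trans-dihydroflavonol 32, which is dehydrogenated in the same medium to the flavonol; the nucleophilic oxidant does not attack the isolated alkenes of the side chain, and both new stereocentres of 32 are lost on oxidation.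

Step 14
Reactants: 33 3-hydroxy-5,7-bis(methoxymethoxy)-2-[2,4-bis(methoxymethoxy)phenyl]-8-[(2R)-5-methyl-2-(prop-1-en-2-yl)hex-4-en-1-yl]-4H-chromen-4-one
Product: 34 kushenol C [2-(2,4-dihydroxyphenyl)-3,5,7-trihydroxy-8-[(2R)-5-methyl-2-(prop-1-en-2-yl)hex-4-en-1-yl]-4H-chromen-4-one]
Conditions: HCl (3 M aq), MeOH, 40 °C
Reagents that add atoms: none
Why: Acid-catalysed acetal exchange with methanol removes the four MOM groups as dimethoxymethane, the chelated C5 ether first; dilute acid at moderate temperature is chosen so that the side-chain alkenes are not protonated, and the stereocentre is not at risk of epimerisation.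

## Compound list

1 | (S)-4-benzyl-1,3-oxazolidin-2-one | O=C1N[C@@H](Cc2ccccc2)CO1 | starting material
2 | 3-methylbut-2-enoyl chloride | CC(C)=CC(=O)Cl | starting material
3 | lithium (S)-4-benzyl-2-oxo-1,3-oxazolidin-3-ide | [Li+].O=C1[N-][C@@H](Cc2ccccc2)CO1 | intermediate
4 | (S)-4-benzyl-3-(3-methylbut-2-enoyl)-1,3-oxazolidin-2-one | CC(C)=CC(=O)N1[C@@H](Cc2ccccc2)COC1=O | intermediate
5 | 1-bromo-3-methylbut-2-ene (prenyl bromide) | CC(C)=CCBr | starting material
6 | sodium (1Z)-1-[(4S)-4-benzyl-2-oxo-1,3-oxazolidin-3-yl]-3-methylbuta-1,3-dien-1-olate | [Na+].C=C(C)/C=C(\[O-])N1[C@@H](Cc2ccccc2)COC1=O | intermediate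
7 | (S)-4-benzyl-3-[(2S)-5-methyl-2-(prop-1-en-2-yl)hex-4-enoyl]-1,3-oxazolidin-2-one | C=C(C)[C@H](CC=C(C)C)C(=O)N1[C@@H](Cc2ccccc2)COC1=O | intermediate
8 | (S)-lavandulol, (2S)-5-methyl-2-(prop-1-en-2-yl)hex-4-en-1-ol | C=C(C)[C@H](CC=C(C)C)CO | intermediate
9 | (S)-lavandulyl iodide, (5S)-6-iodo-2-methyl-5-(prop-1-en-2-yl)hex-2-ene | C=C(C)[C@H](CC=C(C)C)CI | intermediate
10 | phloroglucinol (benzene-1,3,5-triol) | Oc1cc(O)cc(O)c1 | starting material
11 | 3,5-bis(methoxymethoxy)phenol | COCOc1cc(O)cc(OCOC)c1 | intermediate
12 | 3,5-bis(methoxymethoxy)phenyl N-isopropylcarbamate | CC(C)NC(=O)Oc1cc(OCOC)cc(OCOC)c1 | intermediate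
13 | 3,5-bis(methoxymethoxy)phenyl N-(tert-butyldimethylsilyl)-N-isopropylcarbamate | CC(C)N(C(=O)Oc1cc(OCOC)cc(OCOC)c1)[Si](C)(C)C(C)(C)C | intermediate
14 | 2-lithio-3,5-bis(methoxymethoxy)phenyl N-(tert-butyldimethylsilyl)-N-isopropylcarbamate | CC(C)N(C(=O)Oc1cc(OCOC)cc(OCOC)c1[Li])[Si](C)(C)C(C)(C)C | intermediate
15 | 3,5-bis(methoxymethoxy)-2-(trimethylsilyl)phenyl N-(tert-butyldimethylsilyl)-N-isopropylcarbamate | CC(C)N(C(=O)Oc1cc(OCOC)cc(OCOC)c1[Si](C)(C)C)[Si](C)(C)C(C)(C)C | intermediate
16 | 2-lithio-3,5-bis(methoxymethoxy)-6-(trimethylsilyl)phenyl N-(tert-butyldimethylsilyl)-N-isopropylcarbamate | CC(C)N(C(=O)Oc1c([Li])c(OCOC)cc(OCOC)c1[Si](C)(C)C)[Si](C)(C)C(C)(C)C | intermediate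
17 | 2-iodo-3,5-bis(methoxymethoxy)-6-(trimethylsilyl)phenyl N-(tert-butyldimethylsilyl)-N-isopropylcarbamate | CC(C)N(C(=O)Oc1c(I)c(OCOC)cc(OCOC)c1[Si](C)(C)C)[Si](C)(C)C(C)(C)C | intermediate
18 | 2-iodo-3,5-bis(methoxymethoxy)-6-(trimethylsilyl)phenyl N-isopropylcarbamate | CC(C)NC(=O)Oc1c(I)c(OCOC)cc(OCOC)c1[Si](C)(C)C | intermediate
19 | (S)-lavandulylzinc iodide, [(2S)-5-methyl-2-(prop-1-en-2-yl)hex-4-en-1-yl]zinc iodide | C=C(C)[C@H](CC=C(C)C)C[Zn]I | intermediate
20 | 3,5-bis(methoxymethoxy)-2-[(2R)-5-methyl-2-(prop-1-en-2-yl)hex-4-en-1-yl]-6-(trimethylsilyl)phenyl N-isopropylcarbamate | C=C(C)[C@H](CC=C(C)C)Cc1c(OCOC)cc(OCOC)c([Si](C)(C)C)c1OC(=O)NC(C)C | intermediate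
21 | 3,5-bis(methoxymethoxy)-2-[(2R)-5-methyl-2-(prop-1-en-2-yl)hex-4-en-1-yl]-6-(trimethylsilyl)phenol (formed as its DBU salt) | C=C(C)[C@H](CC=C(C)C)Cc1c(OCOC)cc(OCOC)c([Si](C)(C)C)c1O | intermediate
22 | 3,5-bis(methoxymethoxy)-2-[(2R)-5-methyl-2-(prop-1-en-2-yl)hex-4-en-1-yl]-6-(trimethylsilyl)phenyl trifluoromethanesulfonate | C=C(C)[C@H](CC=C(C)C)Cc1c(OCOC)cc(OCOC)c([Si](C)(C)C)c1OS(=O)(=O)C(F)(F)F | intermediate
23 | 2,4-dihydroxybenzaldehyde | O=Cc1ccc(O)cc1O | starting material
24 | 2,4-bis(methoxymethoxy)benzaldehyde | COCOc1ccc(C=O)c(OCOC)c1 | intermediate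
25 | malonic acid | OC(=O)CC(=O)O | starting material
26 | 2-[2,4-bis(methoxymethoxy)benzylidene]malonic acid | OC(=O)C(=Cc1ccc(OCOC)cc1OCOC)C(=O)O | intermediate
27 | (E)-3-[2,4-bis(methoxymethoxy)phenyl]prop-2-enoic acid | O=C(O)/C=C/c1ccc(OCOC)cc1OCOC | intermediate
28 | cesium (E)-3-[2,4-bis(methoxymethoxy)phenyl]prop-2-enoate | [Cs+].[O-]C(=O)/C=C/c1ccc(OCOC)cc1OCOC | intermediate
29 | 4,6-bis(methoxymethoxy)-3-[(2R)-5-methyl-2-(prop-1-en-2-yl)hex-4-en-1-yl]benzyne (aryne across C4a–C8a) | C=C(C)[C@H](CC=C(C)C)CC1=C(OCOC)C=C(OCOC)C#C1 | intermediate
30 | cesium 2-{[(2E)-3-[2,4-bis(methoxymethoxy)phenyl]prop-2-enoyl]oxy}-4,6-bis(methoxymethoxy)-3-[(2R)-5-methyl-2-(prop-1-en-2-yl)hex-4-en-1-yl]benzen-1-ide | [Cs+].C=C(C)[C@H](CC=C(C)C)Cc1c(OCOC)cc(OCOC)[c-]c1OC(=O)/C=C/c1ccc(OCOC)cc1OCOC | intermediate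
31 | (E)-3-[2,4-bis(methoxymethoxy)phenyl]-1-{2-hydroxy-4,6-bis(methoxymethoxy)-3-[(2R)-5-methyl-2-(prop-1-en-2-yl)hex-4-en-1-yl]phenyl}prop-2-en-1-one | C=C(C)[C@H](CC=C(C)C)Cc1c(OCOC)cc(OCOC)c(C(=O)/C=C/c2ccc(OCOC)cc2OCOC)c1O | intermediate
32 | trans-3-hydroxy-5,7-bis(methoxymethoxy)-2-[2,4-bis(methoxymethoxy)phenyl]-8-[(2R)-5-methyl-2-(prop-1-en-2-yl)hex-4-en-1-yl]chroman-4-one (both trans pairs at C2/C3; side-chain centre R) | C=C(C)[C@H](CC=C(C)C)Cc1c(OCOC)cc(OCOC)c2c1OC(c1ccc(OCOC)cc1OCOC)C(O)C2=O | intermediate
33 | 3-hydroxy-5,7-bis(methoxymethoxy)-2-[2,4-bis(methoxymethoxy)phenyl]-8-[(2R)-5-methyl-2-(prop-1-en-2-yl)hex-4-en-1-yl]-4H-chromen-4-one | C=C(C)[C@H](CC=C(C)C)Cc1c(OCOC)cc(OCOC)c2c(=O)c(O)c(-c3ccc(OCOC)cc3OCOC)oc12 | intermediate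
34 | kushenol C, 2-(2,4-dihydroxyphenyl)-3,5,7-trihydroxy-8-[(2R)-5-methyl-2-(prop-1-en-2-yl)hex-4-en-1-yl]-4H-chromen-4-one | C=C(C)[C@H](CC=C(C)C)Cc1c(O)cc(O)c2c(=O)c(O)c(-c3ccc(O)cc3O)oc12 | target

## Step count and least certain steps

Total step count: 14. Longest linear sequence: 9 steps (steps 1–4, 8, 9 and 12–14 from oxazolidinone 1). The ring A branch from phloroglucinol 10 runs through steps 5–9 and 12–14 (8 steps), and the cinnamic acid branch (steps 10 and 11) joins at step 12.

**Step 12 (key step).** The most likely failure is intramolecular consumption of the aryne. The prenyl arm is held three carbons from C8, so its alkene can reach C8a and deliver an allylic hydrogen to C4a in an ene reaction. That process is unimolecular and competes with bimolecular capture by carboxylate, and nothing in the substrate prevents it; only the carboxylate concentration works against it. A second risk is protonation of the aryl anion before acyl transfer, which stops at the aryl ester. The first refinement would be to use the isolated, dried cesium salt of 27.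

The fallback avoids the aryne and installs hydroxyl and acyl group separately. From 12, in situ N-silylation, ortho-lithiation and an iodine quench (the first metalation of step 7 with I2 in place of TMSCl, followed by the aqueous work-up) would give 2-iodo-3,5-bis(methoxymethoxy)phenyl N-isopropylcarbamate F1. Negishi coupling of F1 with 19 as in step 8 would give 3,5-bis(methoxymethoxy)-2-[(2R)-lavandulyl]phenyl N-isopropylcarbamate F2. A second ortho-metalation of F2 by the same N-silylation protocol at the remaining position next to the carbamate, quenched with N-methoxy-N-methylacetamide, would give the 2-acetyl carbamate F3. Cleavage with DBU and Et2NH as in step 9, without triflation, would give 2-hydroxy-4,6-bis(methoxymethoxy)-3-[(2R)-lavandulyl]acetophenone F4. Claisen–Schmidt condensation of F4 with aldehyde 24 (KOH, EtOH) comes back to the route at chalcone 31.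

**Step 13.** Five-membered closure is the likely problem. With an ether at C6' of the chalcone, attack of the phenoxide at the α-carbon of the oxidised enone competes with attack at C2 and leads to an aurone instead of the flavonol.

The fallback separates ring closure from oxidation. From 31, NaOAc in refluxing EtOH would close the ring to 5,7,2',4'-tetrakis(methoxymethoxy)-8-[(2R)-lavandulyl]flavanone F5. Dehydrogenation of F5 with IBX in DMSO at 80 °C would give the flavone F6, which has the constitution of A7. Deprotonation of F6 at C3 with LiN(iPr)2 at −78 °C and trapping with B(OMe)3 would give the C3 dimethyl boronate F7. Oxidation of F7 with H2O2 and AcOH comes back to the route at 33.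

**Step 8.** The alkylzinc reagent may be lost by protonolysis at the carbamate N–H, or the hindered palladium alkyl may undergo β-hydride elimination instead of reductive elimination. A radical 1,2-vinyl shift during zinc insertion would also scramble the chain.

The fallback changes the organometallic partner and the way it is made. From 9, iodine–lithium exchange with t-BuLi in Et2O at −78 °C and trapping with B-methoxy-9-BBN would give the lithium B-lavandulyl-B-methoxy-9-borabicyclo[3.3.1]nonane ate complex F8. A Suzuki–Miyaura coupling of F8 with 18 (PdCl2(dppf), aq K3PO4, DMF) comes back to the route at 20. No radical is formed and the borate is not basic.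

**Step 7.** The first metalation could go to the position between the two MOM ethers (C4 of the phenyl ring) instead of the position beside the carbamate. That would place silicon, and later the whole substitution pattern, wrongly, and the same choice recurs in the second metalation. Carry-over of chlorosilane into the second lithiation would in addition divert part of the second aryllithium to a doubly C-silylated carbamate.

The fallback fixes the silicon position by a halogen instead of a directing group and takes the silylation out of the metalation flask. From 11, amine-mediated ortho-bromination (NBS, iPr2NH cat., CH2Cl2) would give 2-bromo-3,5-bis(methoxymethoxy)phenol F9. O-Silylation with (Me3Si)2NH would give [2-bromo-3,5-bis(methoxymethoxy)phenoxy]trimethylsilane F10. Bromine–lithium exchange with n-BuLi at −78 °C would then trigger a retro-Brook shift of silicon from oxygen to carbon and give 3,5-bis(methoxymethoxy)-2-(trimethylsilyl)phenol F11. Carbamoylation of F11 as in step 6 would give 3,5-bis(methoxymethoxy)-2-(trimethylsilyl)phenyl N-isopropylcarbamate F12. In situ N-silylation of F12 (TBSOTf, TMEDA, Et2O) comes back to the route at 15, from which the second lithiation and the iodine quench of step 7 follow in a flask that has never held chlorosilane.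

**Step 14.** Protonation of a side-chain alkene could be followed by closure of the 7-OH onto the cation (a chroman) or by addition of methanol. Protonation of the isopropenyl group would also place a cation next to the stereocentre.

The fallback avoids protic acid. From 33, TMSOTf with 2,2'-bipyridyl in CH2Cl2 at 0 °C would convert the aryl MOM ethers into silyl ethers and silylate the C3 hydroxyl, giving the pentakis(trimethylsilyl) ether F13 of kushenol C. Hydrolysis of F13 with water in THF comes back to the route at 34.

## Further compounds

F1 | step 12 | 2-iodo-3,5-bis(methoxymethoxy)phenyl N-isopropylcarbamate | CC(C)NC(=O)Oc1cc(OCOC)cc(OCOC)c1I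
F2 | step 12 | 3,5-bis(methoxymethoxy)-2-[(2R)-5-methyl-2-(prop-1-en-2-yl)hex-4-en-1-yl]phenyl N-isopropylcarbamate | C=C(C)[C@H](CC=C(C)C)Cc1c(OCOC)cc(OCOC)cc1OC(=O)NC(C)C
F3 | step 12 | 2-acetyl-3,5-bis(methoxymethoxy)-6-[(2R)-5-methyl-2-(prop-1-en-2-yl)hex-4-en-1-yl]phenyl N-isopropylcarbamate | C=C(C)[C@H](CC=C(C)C)Cc1c(OCOC)cc(OCOC)c(C(C)=O)c1OC(=O)NC(C)C
F4 | step 12 | 1-{2-hydroxy-4,6-bis(methoxymethoxy)-3-[(2R)-5-methyl-2-(prop-1-en-2-yl)hex-4-en-1-yl]phenyl}ethan-1-one | C=C(C)[C@H](CC=C(C)C)Cc1c(OCOC)cc(OCOC)c(C(C)=O)c1O
F5 | step 13 | 5,7-bis(methoxymethoxy)-2-[2,4-bis(methoxymethoxy)phenyl]-8-[(2R)-5-methyl-2-(prop-1-en-2-yl)hex-4-en-1-yl]chroman-4-one (both C2 epimers) | C=C(C)[C@H](CC=C(C)C)Cc1c(OCOC)cc(OCOC)c2c1OC(c1ccc(OCOC)cc1OCOC)CC2=O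
F6 | step 13 | 5,7-bis(methoxymethoxy)-2-[2,4-bis(methoxymethoxy)phenyl]-8-[(2R)-5-methyl-2-(prop-1-en-2-yl)hex-4-en-1-yl]-4H-chromen-4-one | C=C(C)[C@H](CC=C(C)C)Cc1c(OCOC)cc(OCOC)c2c(=O)cc(-c3ccc(OCOC)cc3OCOC)oc12
F7 | step 13 | dimethyl {5,7-bis(methoxymethoxy)-2-[2,4-bis(methoxymethoxy)phenyl]-8-[(2R)-5-methyl-2-(prop-1-en-2-yl)hex-4-en-1-yl]-4-oxo-4H-chromen-3-yl}boronate | C=C(C)[C@H](CC=C(C)C)Cc1c(OCOC)cc(OCOC)c2c(=O)c(B(OC)OC)c(-c3ccc(OCOC)cc3OCOC)oc12
F8 | step 8 | lithium 9-methoxy-9-[(2S)-5-methyl-2-(prop-1-en-2-yl)hex-4-en-1-yl]-9-boranuidabicyclo[3.3.1]nonane | [Li+].C=C(C)[C@H](CC=C(C)C)C[B-]1(OC)C2CCCC1CCC2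
F9 | step 7 | 2-bromo-3,5-bis(methoxymethoxy)phenol | COCOc1cc(O)c(Br)c(OCOC)c1
F10 | step 7 | [2-bromo-3,5-bis(methoxymethoxy)phenoxy]trimethylsilane | COCOc1cc(O[Si](C)(C)C)c(Br)c(OCOC)c1
F11 | step 7 | 3,5-bis(methoxymethoxy)-2-(trimethylsilyl)phenol | COCOc1cc(O)c([Si](C)(C)C)c(OCOC)c1
F12 | step 7 | 3,5-bis(methoxymethoxy)-2-(trimethylsilyl)phenyl N-isopropylcarbamate | CC(C)NC(=O)Oc1cc(OCOC)cc(OCOC)c1[Si](C)(C)C
F13 | step 14 | 8-[(2R)-5-methyl-2-(prop-1-en-2-yl)hex-4-en-1-yl]-3,5,7-tris(trimethylsilyloxy)-2-[2,4-bis(trimethylsilyloxy)phenyl]-4H-chromen-4-one | C=C(C)[C@H](CC=C(C)C)Cc1c(O[Si](C)(C)C)cc(O[Si](C)(C)C)c2c(=O)c(O[Si](C)(C)C)c(-c3ccc(O[Si](C)(C)C)cc3O[Si](C)(C)C)oc12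
A1 | alternative 1 | 3-ethoxycyclobut-2-en-1-one | CCOC1=CC(=O)C1
A2 | alternative 1 | triisopropyl{[(4R)-7-methyl-4-(prop-1-en-2-yl)oct-6-en-1-yn-1-yl]oxy}silane | C=C(C)[C@H](CC=C(C)C)CC#CO[Si](C(C)C)(C(C)C)C(C)C
A3 | alternative 1 | 5-ethoxy-2-[(2R)-5-methyl-2-(prop-1-en-2-yl)hex-4-en-1-yl]-3-(triisopropylsilyloxy)phenol | C=C(C)[C@H](CC=C(C)C)Cc1c(O)cc(OCC)cc1O[Si](C(C)C)(C(C)C)C(C)C
A4 | alternative 2 | 2-{1-[2,4-bis(methoxymethoxy)phenyl]-2-oxoethoxy}-4,6-bis(methoxymethoxy)-3-[(2R)-5-methyl-2-(prop-1-en-2-yl)hex-4-en-1-yl]benzaldehyde | C=C(C)[C@H](CC=C(C)C)Cc1c(OCOC)cc(OCOC)c(C=O)c1OC(C=O)c1ccc(OCOC)cc1OCOC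
A5 | alternative 2 | 3-hydroxy-5,7-bis(methoxymethoxy)-2-[2,4-bis(methoxymethoxy)phenyl]-8-[(2R)-5-methyl-2-(prop-1-en-2-yl)hex-4-en-1-yl]chroman-4-one (mixture at C2 and C3) | C=C(C)[C@H](CC=C(C)C)Cc1c(OCOC)cc(OCOC)c2c1OC(c1ccc(OCOC)cc1OCOC)C(O)C2=O
A6 | alternative 3 | 3-[2,4-bis(methoxymethoxy)phenyl]-1-{2-hydroxy-4,6-bis(methoxymethoxy)-3-[(2R)-5-methyl-2-(prop-1-en-2-yl)hex-4-en-1-yl]phenyl}prop-2-yn-1-one | C=C(C)[C@H](CC=C(C)C)Cc1c(OCOC)cc(OCOC)c(C(=O)C#Cc2ccc(OCOC)cc2OCOC)c1O
A7 | alternative 3 | 5,7-bis(methoxymethoxy)-2-[2,4-bis(methoxymethoxy)phenyl]-8-[(2R)-5-methyl-2-(prop-1-en-2-yl)hex-4-en-1-yl]-4H-chromen-4-one | C=C(C)[C@H](CC=C(C)C)Cc1c(OCOC)cc(OCOC)c2c(=O)cc(-c3ccc(OCOC)cc3OCOC)oc12
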